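**Plan**
Cuts (phthalide numbering for ring B: C1 carbonyl, O2, C3 lactol carbon, C3a to C7a benzene ring): first the O3–acyl bond of an (R)-propanoate that masks the lactol, then the benzylic CH2–O bond to the ring A carboxylate, then the lactone bond C1–O2, and last the ring B bonds C3a–C7a and C5–C6.
Enabling feature: ring B is a resorcinol with oxygens at C5 and C7, the pattern of a cyclohexane-1,3-dione. Its six carbons divide into C6–C7–C7a (a β-keto ester unit bearing C1 and the C6 methyl) and C3a–C4–C5 (an enoate unit bearing C3 as an acetal).
Forward order: ring B is built first from the two acyclic three-carbon units and aromatised. The lactone ring closes second on acid hydrolysis, the C6 methyl is then brominated, and ring A (from atraric acid) is joined last as its carboxylate.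
Stereochemistry: C3 is the only stereocentre. It is set by acylative dynamic kinetic resolution of the racemising lactol with a chiral isothiourea, carried as a configurationally fixed acylal, and freed in the last step by a lipase alcoholysis that breaks only the acyl–oxygen bond.

Key step: step 1

Assumption: the C3 lactol loses its configuration only through acid- or base-promoted ring–chain tautomerism with the achiral formyl acid, so it is taken to hold its configuration in neutral aprotic media at low temperature and is unveiled only in the final operation.

Step 1
Reactants: 1 methyl 3-oxopentanoate; 2 methyl (E)-4,4-dimethoxybut-2-enoate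
Product: 5 methyl 6-(dimethoxymethyl)-2-hydroxy-4-methoxy-3-methylbenzoate, via Michael adduct 3 (not isolated), via cyclohexanedione 4 (not isolated)
Conditions: NaOMe (1.1 equiv), MeOH, reflux; cool to 0 °C, HCl in MeOH (1.1 equiv); I2 (1.5 equiv), MeOH, reflux; aq Na2S2O3/NaHCO3 quench
Reagents that add atoms: methanol, CO
Why: NaOMe deprotonates 1 at the carbon between its two carbonyls (future C7a), which adds to the β-carbon of 2 (future C3a) to give 3; after proton transfer the enolate on the ethyl side of the ketone (future C6) attacks the former enoate ester (future C5), expels methoxide and is drained into the stabilised enolate of 4. This Dieckmann-type closure is 6-(enolendo)-exo-trig and forms the only ring of the step. The sequence is the classical Michael–Dieckmann route from β-keto esters and crotonates to dihydro-orsellinates, joined to the known iodine–methanol aromatisation of cyclohexane-1,3-diones to methoxyphenols. After neutralisation, the HI released by the first iodination catalyses enol ether formation at C5, and iodination followed by loss of HI then takes the ring to the arene. The step needs O-methylation at C5 and not at C7, which is secured because the C7 enol is tied to the neighbouring ester by a hydrogen bond and is flanked on both sides, and it needs the acetal to persist, which is secured because acetal exchange in methanol is degenerate. The three stereocentres of 4 are erased on aromatisation, so none has to be controlled.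

Step 2
Reactants: 5 methyl 6-(dimethoxymethyl)-2-hydroxy-4-methoxy-3-methylbenzoate
Product: 6 rac-3,7-dihydroxy-5-methoxy-6-methylphthalide
Conditions: 2 M aq HCl, THF, 60 °C
Reagents that add atoms: water, O
Why: Acid hydrolysis of the dimethyl acetal frees the aldehyde, whose hydrate attacks the neighbouring ester in a 5-exo-trig intramolecular transesterification (the neighbouring-group-assisted ester cleavage known for 2-formylbenzoates), so the racemic pseudo-acid should form while the aryl methyl ether and the phenol are inert.

Step 3
Reactants: 6 rac-3,7-dihydroxy-5-methoxy-6-methylphthalide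
Product: 7 (3R)-7-hydroxy-5-methoxy-6-methyl-3-(propanoyloxy)phthalide
Conditions: (EtCO)2O (1.2 equiv), benzotetramisole [2-phenyl-2,3-dihydrobenzo[d]imidazo[2,1-b]thiazole, 5 mol %] of the appropriate handedness for the (3R) product, iPr2NEt (1.2 equiv), CHCl3, 0 °C
Reagents that add atoms: propanoic anhydride, CCC(=O)OC(=O)CC
Why: Acylative dynamic kinetic resolution of a 3-hydroxyphthalide by a chiral Lewis base, in which the amine interconverts the lactol enantiomers through the achiral formyl benzoate faster than they are acylated, the N-propanoyl isothiouronium ion of the chosen hand should acylate the (R)-lactol preferentially (both catalyst enantiomers are equally available), and the chelated, doubly flanked C7 phenol should stay free at this stoichiometry.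

Step 4
Reactants: 7 (3R)-7-hydroxy-5-methoxy-6-methyl-3-(propanoyloxy)phthalide
Product: 8 (3R)-7-(tert-butyldimethylsilyloxy)-5-methoxy-6-methyl-3-(propanoyloxy)phthalide
Conditions: TBSOTf (1.2 equiv), 2,6-lutidine (1.5 equiv), CH2Cl2, 0 °C
Reagents that add atoms: tert-butyldimethylsilyl triflate, CC(C)(C)[Si](C)(C)OS(=O)(=O)C(F)(F)F
Why: Standard silylation of a hindered, hydrogen-bonded phenol with a silyl triflate and a non-nucleophilic pyridine base, a medium that holds no nucleophile able to cleave or exchange the C3 acylal, so the stereocentre is not touched.

Step 5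
Reactants: 8 (3R)-7-(tert-butyldimethylsilyloxy)-5-methoxy-6-methyl-3-(propanoyloxy)phthalide
Product: 9 (3R)-6-(bromomethyl)-7-(tert-butyldimethylsilyloxy)-5-methoxy-3-(propanoyloxy)phthalide
Conditions: NBS (1.05 equiv), azobisisobutyronitrile (5 mol %), PhCF3, 80 °C
Reagents that add atoms: N-bromosuccinimide, O=C1CCC(=O)N1Br
Why: Wohl–Ziegler bromination, in which the electrophilic bromine atom abstracts hydrogen from the methyl group flanked by two oxygen donors (as in the known brominations of 4-methyl-3,5-dialkoxybenzoates and of silyl-protected o-cresols), while the C3–H bond is polarity-mismatched because it carries two acyloxy groups and the non-polar medium disfavours ionic bromination at C4.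

Step 6
Reactants: 10 atraric acid (methyl 2,4-dihydroxy-3,6-dimethylbenzoate)
Product: 11 methyl 2-hydroxy-4-methoxy-3,6-dimethylbenzoate
Conditions: MeI (1.1 equiv), K2CO3 (1.1 equiv), acetone, reflux
Reagents that add atoms: iodomethane, CI
Why: Williamson ether synthesis in which the C2 hydroxyl is held back by its hydrogen bond to the ester, so one equivalent of MeI should alkylate only the free C4 phenol.

Step 7
Reactants: 11 methyl 2-hydroxy-4-methoxy-3,6-dimethylbenzoate
Product: 12 2-hydroxy-4-methoxy-3,6-dimethylbenzoic acid (rhizonic acid)
Conditions: KOH (4 equiv), DMSO–H2O, 80 °C; then cold 1 M HCl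
Reagents that add atoms: potassium hydroxide, [K+].[OH-]
Why: Saponification of a di-ortho-substituted benzoate by the poorly solvated hydroxide of aqueous DMSO, with cold acidification to avoid the decarboxylation to which electron-rich salicylic acids are prone on heating.

Step 8
Reactants: 9 (3R)-6-(bromomethyl)-7-(tert-butyldimethylsilyloxy)-5-methoxy-3-(propanoyloxy)phthalide; 12 2-hydroxy-4-methoxy-3,6-dimethylbenzoic acid
Product: 14 (3R)-7-hydroxy-6-[(2-hydroxy-4-methoxy-3,6-dimethylbenzoyl)oxymethyl]-5-methoxy-3-(propanoyloxy)phthalide, via coupled silyl ether 13 (not isolated)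
Conditions: 12 (1.1 equiv), KHCO3 (1.2 equiv), DMF, 0 °C to rt; then Et3N·3HF (1.5 equiv), rt
Reagents that add atoms: none
Why: SN2 alkylation of a potassium carboxylate by an activated benzylic bromide (KHCO3 ionises only the carboxylic acid and leaves the chelated phenol and the acylal alone), followed in the same flask by acidic fluoride cleavage of the aryl silyl ether, which frees the C7 phenol without forming the phenoxide that could expel the new ester, and any early desilylation would pass through an o-quinone methide that the same carboxylate captures to give the same product.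

Step 9
Reactants: 14 (3R)-7-hydroxy-6-[(2-hydroxy-4-methoxy-3,6-dimethylbenzoyl)oxymethyl]-5-methoxy-3-(propanoyloxy)phthalide
Product: 15 (3R)-3,7-dihydroxy-6-[(2-hydroxy-4-methoxy-3,6-dimethylbenzoyl)oxymethyl]-5-methoxyphthalide (target)
Conditions: Candida antarctica lipase B on acrylic resin, n-BuOH (3 equiv), MTBE, 5 °C; filter, concentrate cold, crystallise
Reagents that add atoms: none
Why: Lipase-catalysed transesterification of a hemiacetal ester (known for acyloxyfuranones and related to the esterase cleavage of phthalidyl esters), in which the serine attacks the propanoyl carbonyl so the C3–O3 bond stays intact and the (R) configuration is retained, the empirical size rule for secondary alcohols (arene large, O2 medium) marks the (R)-ester as the fast-reacting one, the hindered ring A benzoate and the lactone are no substrates, and the cold, base-free aprotic medium leaves little room for ring–chain tautomerism.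

**Compound list**
1 | methyl 3-oxopentanoate | CCC(=O)CC(=O)OC | starting material
2 | methyl (E)-4,4-dimethoxybut-2-enoate | COC(OC)/C=C/C(=O)OC | starting material
3 | dimethyl 3-(dimethoxymethyl)-2-propanoylpentanedioate (Michael adduct, racemic diastereomer mixture, not isolated) | CCC(=O)C(C(=O)OC)C(CC(=O)OC)C(OC)OC | intermediate
4 | methyl 6-(dimethoxymethyl)-3-methyl-2,4-dioxocyclohexane-1-carboxylate (racemic diastereomer mixture, formed as its sodium enolate, not isolated) | COC(=O)C1C(C(OC)OC)CC(=O)C(C)C1=O | intermediate
5 | methyl 6-(dimethoxymethyl)-2-hydroxy-4-methoxy-3-methylbenzoate | COC(=O)c1c(O)c(C)c(OC)cc1C(OC)OC | intermediate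
6 | rac-3,7-dihydroxy-5-methoxy-6-methylphthalide | COc1cc2c(c(O)c1C)C(=O)OC2O | intermediate
7 | (3R)-7-hydroxy-5-methoxy-6-methyl-3-(propanoyloxy)phthalide | COc1cc2c(c(O)c1C)C(=O)O[C@H]2OC(=O)CC | intermediate
8 | (3R)-7-(tert-butyldimethylsilyloxy)-5-methoxy-6-methyl-3-(propanoyloxy)phthalide | COc1cc2c(c(O[Si](C)(C)C(C)(C)C)c1C)C(=O)O[C@H]2OC(=O)CC | intermediate
9 | (3R)-6-(bromomethyl)-7-(tert-butyldimethylsilyloxy)-5-methoxy-3-(propanoyloxy)phthalide | COc1cc2c(c(O[Si](C)(C)C(C)(C)C)c1CBr)C(=O)O[C@H]2OC(=O)CC | intermediate
10 | atraric acid, methyl 2,4-dihydroxy-3,6-dimethylbenzoate | COC(=O)c1c(C)cc(O)c(C)c1O | starting material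
11 | methyl 2-hydroxy-4-methoxy-3,6-dimethylbenzoate | COC(=O)c1c(C)cc(OC)c(C)c1O | intermediate
12 | 2-hydroxy-4-methoxy-3,6-dimethylbenzoic acid (rhizonic acid) | COc1cc(C)c(C(=O)O)c(O)c1C | intermediate
13 | (3R)-7-(tert-butyldimethylsilyloxy)-6-[(2-hydroxy-4-methoxy-3,6-dimethylbenzoyl)oxymethyl]-5-methoxy-3-(propanoyloxy)phthalide (not isolated) | COc1cc(C)c(C(=O)OCc2c(OC)cc3c(c2O[Si](C)(C)C(C)(C)C)C(=O)O[C@H]3OC(=O)CC)c(O)c1C | intermediate
14 | (3R)-7-hydroxy-6-[(2-hydroxy-4-methoxy-3,6-dimethylbenzoyl)oxymethyl]-5-methoxy-3-(propanoyloxy)phthalide | COc1cc(C)c(C(=O)OCc2c(OC)cc3c(c2O)C(=O)O[C@H]3OC(=O)CC)c(O)c1C | intermediate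
15 | (3R)-3,7-dihydroxy-6-[(2-hydroxy-4-methoxy-3,6-dimethylbenzoyl)oxymethyl]-5-methoxyphthalide | COc1cc(C)c(C(=O)OCc2c(OC)cc3c(c2O)C(=O)O[C@H]3O)c(O)c1C | target

Total step count: 9. Longest linear sequence: 7 steps (1, 2, 3, 4, 5, 8, 9). Steps 6 and 7 form the two-step side branch to the ring A acid.

**Steps most likely to fail**

Step 9. The freed lactol may lose its configuration through ring–chain tautomerism while it stays in contact with the enzyme carrier and the alcohol. The lipase may also turn over the bulky ester too slowly for the release to outrun that process. The fallback takes the stereochemistry from a physical separation instead of from the acylal.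
- Setting out from 14, the propanoate is hydrolysed without regard to configuration in pH 7.5 phosphate buffer–THF, and the solution is acidified cold to pH 3. This should give the racemic lactol rac-3,7-dihydroxy-6-[(2-hydroxy-4-methoxy-3,6-dimethylbenzoyl)oxymethyl]-5-methoxyphthalide F1.
- This racemate is resolved by preparative supercritical-fluid chromatography on an immobilised amylose carbamate phase (CO2/2-propanol containing formic acid, sub-ambient column).
- The (R) fraction is collected into cold solvent and crystallised at once, which comes back to the route at 15.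
- The (S) fraction is re-equilibrated with a trace of iPr2NEt and recycled.

Step 5. Ionic bromination of the ring at C4 (ortho to the methoxy group, para to the silyloxy group) may outrun hydrogen abstraction from the methyl group, and hydrogen abstraction at C3 would destroy the acylal. The fallback redesigns the substrate electronically instead of adjusting the bromination.
- Setting out from 7, the phenol is capped with Boc2O and catalytic 4-(dimethylamino)pyridine in CH2Cl2. This gives the electron-poor carbonate (3R)-7-(tert-butoxycarbonyloxy)-5-methoxy-6-methyl-3-(propanoyloxy)phthalide F2, whose arene is deactivated towards electrophilic bromine.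
- Radical bromination with NBS should then give (3R)-6-(bromomethyl)-7-(tert-butoxycarbonyloxy)-5-methoxy-3-(propanoyloxy)phthalide F3.
- Alkylation of 12 with KHCO3 in DMF should give (3R)-7-(tert-butoxycarbonyloxy)-6-[(2-hydroxy-4-methoxy-3,6-dimethylbenzoyl)oxymethyl]-5-methoxy-3-(propanoyloxy)phthalide F4.
- Brief treatment with CF3CO2H in CH2Cl2 at 0 °C removes the carbonate and comes back to the route at 14.

Step 1. In hot methanolic HI the acetal may not remain a spectator.
- It may close onto the ester to give the 3-methoxy pseudo-ester.
- It may lose methanol towards C3a and then tautomerise, which would aromatise the ring by internal redox and leave C3 at the alcohol level.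
- O-methylation may also be incompletely selective between C5 and C7.

The fallback keeps the annulation and separates etherification from dehydrogenation without strong acid.
- It sets out from 4, now isolated by acidifying the annulation mixture to pH 4. Treatment with HC(OMe)3 and catalytic camphorsulfonic acid in MeOH at rt should give the vinylogous ester methyl 6-(dimethoxymethyl)-4-methoxy-3-methyl-2-oxocyclohex-3-ene-1-carboxylate F5.
- The only strongly acidic C–H left (C7a) is selenylated with NaH and PhSeCl in THF at 0 °C, anti to the acetal-bearing substituent. This gives methyl 6-(dimethoxymethyl)-4-methoxy-3-methyl-2-oxo-1-(phenylselanyl)cyclohex-3-ene-1-carboxylate F6.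
- Oxidation with H2O2 and pyridine in CH2Cl2 at 0 °C triggers selenoxide syn-elimination across C7a–C3a, and tautomerisation comes back to the route at 5.

**Further compounds**
F1 | step 9 | rac-3,7-dihydroxy-6-[(2-hydroxy-4-methoxy-3,6-dimethylbenzoyl)oxymethyl]-5-methoxyphthalide | COc1cc(C)c(C(=O)OCc2c(OC)cc3c(c2O)C(=O)OC3O)c(O)c1C
F2 | step 5 | (3R)-7-(tert-butoxycarbonyloxy)-5-methoxy-6-methyl-3-(propanoyloxy)phthalide | COc1cc2c(c(OC(=O)OC(C)(C)C)c1C)C(=O)O[C@H]2OC(=O)CC
F3 | step 5 | (3R)-6-(bromomethyl)-7-(tert-butoxycarbonyloxy)-5-methoxy-3-(propanoyloxy)phthalide | COc1cc2c(c(OC(=O)OC(C)(C)C)c1CBr)C(=O)O[C@H]2OC(=O)CC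
F4 | step 5 | (3R)-7-(tert-butoxycarbonyloxy)-6-[(2-hydroxy-4-methoxy-3,6-dimethylbenzoyl)oxymethyl]-5-methoxy-3-(propanoyloxy)phthalide | COc1cc(C)c(C(=O)OCc2c(OC)cc3c(c2OC(=O)OC(C)(C)C)C(=O)O[C@H]3OC(=O)CC)c(O)c1C
F5 | step 1 | methyl 6-(dimethoxymethyl)-4-methoxy-3-methyl-2-oxocyclohex-3-ene-1-carboxylate (racemic diastereomer mixture) | COC(=O)C1C(C(OC)OC)CC(OC)=C(C)C1=O
F6 | step 1 | methyl 6-(dimethoxymethyl)-4-methoxy-3-methyl-2-oxo-1-(phenylselanyl)cyclohex-3-ene-1-carboxylate (racemic) | COC(=O)C1([Se]c2ccccc2)C(C(OC)OC)CC(OC)=C(C)C1=O
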